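The upper epoxy-ketone ring (C1–C4, C4a, C8a) is carried as an aromatic 1-naphthol and dearomatised only after the halves are joined. The key step grows it on a salicylate-derived aroyl sulfoxonium ylide, an open-chain precursor: a [Cp*RhCl2]2-catalysed C–H annulation with vinyl acetate forms C4a–C4 and C2–C3 in one operation. It exploits the aryl ketone edge of ring A: the C1 carbonyl on C8a steers metalation to C4a, and the ylide carbon C2 is a latent carbene. The naphthyllithium then adds to an enantioenriched lower epoxy-ketone to set C4′; PhI(OAc)2 oxidation, ketal exchange, chlorination and epoxidation complete the cage.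

Key step: step 7

Remark: upper unit numbering is C1 (ketone), C2/C3 (epoxide), C4 (spiroketal carbon), C5 (bonded to C4′), C7 (Cl), C8 (OH); lower unit is C1′ (carbinol), C2′/C3′ (epoxide), C4′ (quaternary), C5′ (ketal O), C7′ (Cl), C8′ (OH); hydride donors are assumed to attack 2,3-epoxy-1-tetralones anti to the epoxide oxygen.

Step 1
Reactants: 1 naphthazarin (5,8-dihydroxynaphthalene-1,4-dione)
Product: 2 5,8-bis(allyloxy)naphthalene-1,4-dione
Conditions: allyl bromide, Ag2O, CHCl3, rt, dark
Reagents that add atoms: allyl bromide, C=CCBr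
Why: Silver-oxide-promoted Williamson (Purdie) O-alkylation should etherify both chelated peri hydroxyls and keep the quinone symmetric for the later desymmetrisation.

Step 2
Reactants: 2 5,8-bis(allyloxy)naphthalene-1,4-dione
Product: 3 meso-(2R,3S)-5,8-bis(allyloxy)-2,3-epoxy-2,3-dihydronaphthalene-1,4-dione
Conditions: 30% H2O2, Na2CO3, THF–H2O, 0 °C
Reagents that add atoms: hydrogen peroxide, OO
Why: Weitz–Scheffer nucleophilic epoxidation of the electron-poor quinone double bond should give the cis-fused epoxide, which is meso, so no stereocontrol is needed yet.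

Step 3
Reactants: 3 meso-(2R,3S)-5,8-bis(allyloxy)-2,3-epoxy-2,3-dihydronaphthalene-1,4-dione
Product: 4 (2R,3R,4R)-5,8-bis(allyloxy)-2,3-epoxy-4-hydroxy-3,4-dihydronaphthalen-1(2H)-one
Conditions: RuCl[(S,S)-TsDPEN](p-cymene) (2 mol %), HCO2H–Et3N (5:2), CH2Cl2, 0 °C
Reagents that add atoms: none
Why: Noyori–Ikariya asymmetric transfer hydrogenation should desymmetrise the meso dione: hydride adds anti to the epoxide oxygen (hydroxyl cis to the epoxide) and the (S,S)-catalyst accepts only the enantiotopic carbonyl that shows its tetralone-preferred face on that side, which sets the carbinol carbon (C1′) as R and with it the absolute configuration of C2′ and C3′, while the remaining carbonyl is the mismatched one.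

Step 4
Reactants: 5 methyl 5-bromo-2-hydroxybenzoate
Product: 6 methyl 5-bromo-3-chloro-2-hydroxybenzoate
Conditions: NCS, p-TsOH (10 mol %), MeCN, 50 °C
Reagents that add atoms: N-chlorosuccinimide, O=C1CCC(=O)N1Cl
Why: Electrophilic aromatic chlorination should go ortho to the phenol at C3, the only activated free position, since the para position carries bromine.

Step 5
Reactants: 6 methyl 5-bromo-3-chloro-2-hydroxybenzoate
Product: 7 methyl 2-(allyloxy)-5-bromo-3-chlorobenzoate
Conditions: allyl bromide, K2CO3, DMF, 50 °C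
Reagents that add atoms: allyl bromide, C=CCBr
Why: Williamson etherification masks the phenol, which would otherwise capture the carbene equivalent of step 7, as an allyl ether that zerovalent palladium removes later.

Step 6
Reactants: 7 methyl 2-(allyloxy)-5-bromo-3-chlorobenzoate
Product: 8 1-[2-(allyloxy)-5-bromo-3-chlorophenyl]-2-(dimethyl-oxo-λ6-sulfanylidene)ethan-1-one
Conditions: Me3S(O)I, KOt-Bu, THF, reflux; then 7, 0 °C to rt
Reagents that add atoms: trimethylsulfoxonium iodide, C[S+](C)(C)=O.[I-]
Why: Acyl substitution of the ester by dimethylsulfoxonium methylide (Corey–Chaykovsky reagent) followed by deprotonation should give the stabilised β-keto sulfoxonium ylide, the aryl halides and the allyl ether being inert.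

Step 7
Reactants: 8 1-[2-(allyloxy)-5-bromo-3-chlorophenyl]-2-(dimethyl-oxo-λ6-sulfanylidene)ethan-1-one; 9 vinyl acetate
Product: 11 8-(allyloxy)-5-bromo-7-chloronaphthalen-1-ol, via naphthalen-1(4H)-one keto tautomer 10 (not isolated)
Conditions: [Cp*RhCl2]2 (4 mol %), AgSbF6 (16 mol %), NaOAc (30 mol %), vinyl acetate (5 equiv), ClCH2CH2Cl, 80 °C
Reagents that add atoms: vinyl acetate, CC(=O)OC=C
Why: Proposed new method: the ylide carbonyl (C1) holds trivalent Cp*Rh at the only free ortho C–H (the future C4a), vinyl acetate inserts into the aryl–Rh bond with the aryl group on its CH2 terminus (C4a–C4 bond) and rhodium on the acetoxy carbon, loss of Me2SO from the coordinated ylide gives a rhodium carbene at C2 into which the alkyl group migrates (C2–C3 bond), and β-acetoxy elimination releases naphthalen-1(4H)-one 10, which tautomerises to 11. The closest known reaction types are the [Cp*RhCl2]2-catalysed C–H activation/[4+2] annulation of aroyl sulfoxonium ylides with internal alkynes to 1-naphthols and the use of vinyl acetate as an acetylene equivalent in Cp*Rh C–H annulations of benzamides; an alkyne itself cannot deliver the unsubstituted C3–C4 unit needed here. The single new ring closes as a formal [4+2] annulation, the ring-closing event being the migratory insertion of the rhodium-bound alkyl into the carbene (six-membered ring), and no stereocentre is formed. Site selectivity is secured because the second ortho position carries the allyloxy group, insertion regiochemistry follows the known preference of vinyl esters (aryl to CH2), and chemoselectivity over C–Br, C–Cl and the allyl ether rests on the reluctance of trivalent rhodium to undergo oxidative addition under these conditions.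

Step 8
Reactants: 11 8-(allyloxy)-5-bromo-7-chloronaphthalen-1-ol; 4 (2R,3R,4R)-5,8-bis(allyloxy)-2,3-epoxy-4-hydroxy-3,4-dihydronaphthalen-1(2H)-one
Product: 14 8-(allyloxy)-7-chloro-5-[(1′R,2′R,3′R,4′S)-5′,8′-bis(allyloxy)-2′,3′-epoxy-1′,4′-dihydroxy-1′,2′,3′,4′-tetrahydronaphthalen-4′-yl]naphthalen-1-ol, via lithium alkoxide of the epoxy ketone 12 (not isolated), via dilithiated naphthol 13 (not isolated)
Conditions: 11, n-BuLi (2.05 equiv), THF, −78 °C; 4, LiN(SiMe3)2 (1.0 equiv), THF, −78 °C; mix, −78 to −40 °C; aq. NH4Cl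
Reagents that add atoms: none
Why: Bromine–lithium exchange on the lithium naphtholate gives a C5 aryllithium whose 1,2-addition to the C4′ ketone should occur anti to the epoxide oxygen (Felkin-type and less hindered face), so the new C4′ hydroxyl is cis to the epoxide, and the cis C1′ alkoxide cannot undergo Payne rearrangement.

Step 9
Reactants: 14 the coupled triol of step 8
Product: 16 mixed methyl ketal (quinone monoketal; both C4 epimers), via peri-fused naphthofuran naphthol 15 (not isolated)
Conditions: PhI(OAc)2 (2.2 equiv), MeOH–CH2Cl2, 0 °C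
Reagents that add atoms: methanol, CO
Why: Oxidative dearomatisation of the 1-naphthol by trivalent iodine is para-selective: the peri C4′ hydroxyl should capture C4 first (five-membered ring), and a second oxidation with methanol capture gives the quinone monoketal with C1 as ketone; both C4 epimers are carried on because C4 is re-ionised in step 12.

Step 10
Reactants: 16 mixed methyl ketal
Product: 17 1′-O-(4-nitrobenzoyl) ester with inverted C1′ (1′S; ester trans to the epoxide oxygen)
Conditions: 4-O2NC6H4CO2H, PPh3, DIAD, THF, 0 °C to rt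
Reagents that add atoms: 4-nitrobenzoic acid, OC(=O)c1ccc(cc1)[N+](=O)[O-]
Why: The Mitsunobu reaction should invert C1′ by SN2 displacement, turning the cis into the required trans epoxy alcohol, with no other free hydroxyl or phenol present.

Step 11
Reactants: 17 trans 4-nitrobenzoate
Product: 18 tris-phenol with free trans C1′ hydroxyl (ring B as hydroquinone; C4 methyl ketal)
Conditions: Pd(PPh3)4 (5 mol %), K2CO3, MeOH, rt, degassed; pH 7 buffer
Reagents that add atoms: none
Why: Zerovalent palladium should cleave the three aryl allyl ethers through π-allyl complexes (Tsuji–Trost deallylation, methoxide as acceptor) while the same carbonate–methanol medium transesterifies the activated ester, leaving epoxide, enone and ketal untouched.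

Step 12
Reactants: 18 tris-phenol
Product: 19 cage enone (spiroketal closed, C2=C3 enone, no chlorine on ring B)
Conditions: CSA (20 mol %), 4 Å MS, CH2Cl2, 0 °C to rt, Ar
Reagents that add atoms: none
Why: Acid-catalysed intramolecular transketalisation: the C4 methoxy group leaves and the C5′ phenol closes the six-membered dioxin ring on the oxocarbenium ion, C4 being forced into the single configuration that the C4′ bridgehead allows.

Step 13
Reactants: 19 cage enone
Product: 20 7,7′-dichloro cage enone
Conditions: NCS (1.05 equiv), MeCN, 0 °C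
Reagents that add atoms: N-chlorosuccinimide, O=C1CCC(=O)N1Cl
Why: Electrophilic aromatic chlorination should take C7′, the only open position ortho to a free phenol, since ring A offers only C6, which is meta to its hydroxyl and para to the acyl carbon.

Step 14
Reactants: 20 7,7′-dichloro cage enone
Product: 21 target CNP0289684.3
Conditions: t-BuOOH, 1,5,7-triazabicyclo[4.4.0]dec-5-ene, PhMe, 0 °C
Reagents that add atoms: tert-butyl hydroperoxide, CC(C)(C)OO
Why: Weitz–Scheffer nucleophilic epoxidation of the C2=C3 enone: the peroxide anion should add to C3 from the face opposite the pseudo-axial C4–O–C5′ aryl ether (ring B), that is syn to the bridging oxygen, and ring closure sets C2 and C3 cis on that face.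

Compound list
1 | naphthazarin (5,8-dihydroxynaphthalene-1,4-dione) | O=C1C=CC(=O)c2c(O)ccc(O)c12 | starting material
2 | 5,8-bis(allyloxy)naphthalene-1,4-dione | O=C1C=CC(=O)c2c(OCC=C)ccc(OCC=C)c12 | intermediate
3 | meso-(2R,3S)-5,8-bis(allyloxy)-2,3-epoxy-2,3-dihydronaphthalene-1,4-dione | C=CCOc1ccc(OCC=C)c2c1C(=O)[C@@H]1O[C@@H]1C2=O | intermediate
4 | (2R,3R,4R)-5,8-bis(allyloxy)-2,3-epoxy-4-hydroxy-3,4-dihydronaphthalen-1(2H)-one (OH cis to the epoxide oxygen; its C1 is C4′ and its C4 is C1′ of the target) | C=CCOc1ccc(OCC=C)c2c1C(=O)[C@@H]1O[C@@H]1[C@@H]2O | intermediate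
5 | methyl 5-bromo-2-hydroxybenzoate | COC(=O)c1cc(Br)ccc1O | starting material
6 | methyl 5-bromo-3-chloro-2-hydroxybenzoate | COC(=O)c1cc(Br)cc(Cl)c1O | intermediate
7 | methyl 2-(allyloxy)-5-bromo-3-chlorobenzoate | COC(=O)c1cc(Br)cc(Cl)c1OCC=C | intermediate
8 | 1-[2-(allyloxy)-5-bromo-3-chlorophenyl]-2-(dimethyl-oxo-λ6-sulfanylidene)ethan-1-one (aroyl sulfoxonium ylide) | CS(C)(=O)=CC(=O)c1cc(Br)cc(Cl)c1OCC=C | intermediate
9 | vinyl acetate | CC(=O)OC=C | starting material
10 | 8-(allyloxy)-5-bromo-7-chloronaphthalen-1(4H)-one (keto tautomer, not isolated) | O=C1C=CCc2c(Br)cc(Cl)c(OCC=C)c12 | intermediate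
11 | 8-(allyloxy)-5-bromo-7-chloronaphthalen-1-ol | Oc1cccc2c(Br)cc(Cl)c(OCC=C)c12 | intermediate
12 | lithium alkoxide of 4 (not isolated) | C=CCOc1ccc(OCC=C)c2c1C(=O)[C@@H]1O[C@@H]1[C@@H]2O[Li] | intermediate
13 | O,5-dilithio derivative of 11 (not isolated) | [Li]Oc1cccc2c([Li])cc(Cl)c(OCC=C)c12 | intermediate
14 | 8-(allyloxy)-7-chloro-5-[(1′R,2′R,3′R,4′S)-5′,8′-bis(allyloxy)-2′,3′-epoxy-1′,4′-dihydroxy-1′,2′,3′,4′-tetrahydronaphthalen-4′-yl]naphthalen-1-ol (both lower-ring hydroxyls cis to the epoxide oxygen, naphthyl trans) | C=CCOc1ccc(OCC=C)c2c1[C@](c1cc(Cl)c(OCC=C)c3c(O)cccc13)(O)[C@@H]1O[C@@H]1[C@@H]2O | intermediate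
15 | peri-fused naphthofuran naphthol: 14 with the C4′ oxygen bonded to C4 of the naphthol (2H-naphtho[1,8-bc]furan; 1-OH free; not isolated) | C=CCOc1ccc(OCC=C)c2c1[C@](c1cc(Cl)c(OCC=C)c3c(O)ccc4c13)(O4)[C@@H]1O[C@@H]1[C@@H]2O | intermediate
16 | mixed methyl ketal: C1 ketone, C2=C3, C4 bearing OMe and the C4′ oxygen (both C4 epimers); lower ring (1′R,2′R,3′R,4′S) with cis 1′-OH | C=CCOc1ccc(OCC=C)c2c1[C@](c1cc(Cl)c(OCC=C)c3C(=O)C=CC4(OC)c13)(O4)[C@@H]1O[C@@H]1[C@@H]2O | intermediate
17 | 4-nitrobenzoate of 16 with inverted C1′ (1′S,2′R,3′R,4′S; ester trans to the epoxide oxygen) | C=CCOc1ccc(OCC=C)c2c1[C@](c1cc(Cl)c(OCC=C)c3C(=O)C=CC4(OC)c13)(O4)[C@@H]1O[C@@H]1[C@H]2OC(=O)c1ccc(cc1)[N+](=O)[O-] | intermediate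
18 | tris-phenol: free 8-OH, 5′-OH, 8′-OH and trans 1′-OH (1′S); C4 methyl ketal, both epimers | Oc1ccc(O)c2c1[C@](c1cc(Cl)c(O)c3C(=O)C=CC4(OC)c13)(O4)[C@@H]1O[C@@H]1[C@H]2O | intermediate
19 | cage enone: C4 bonded to the C4′ oxygen and the C5′ oxygen, C2=C3 enone, 7-Cl, 8-OH, 8′-OH, lower epoxide and trans 1′-OH, spatial arrangement as in the target | O=C1c2c(O)c(Cl)cc3c2[C@@]2(Oc4ccc(O)c5c4[C@]3(O2)[C@@H]2O[C@@H]2[C@H]5O)C=C1 | intermediate
20 | 7,7′-dichloro cage enone (19 chlorinated at C7′) | O=C1c2c(O)c(Cl)cc3c2[C@@]2(Oc4cc(Cl)c(O)c5c4[C@]3(O2)[C@@H]2O[C@@H]2[C@H]5O)C=C1 | intermediate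
21 | CNP0289684.3, (2S,3R,4S,1′S,2′R,3′R,4′S) in the unit numbering of the remark | O=C1c2c(O)c(Cl)cc3c2[C@@]2(Oc4cc(Cl)c(O)c5c4[C@]3(O2)[C@@H]2O[C@@H]2[C@H]5O)[C@@H]2O[C@H]12 | target

Total step count: 14. Longest linear sequence: 11 steps (steps 4 to 14 from methyl 5-bromo-2-hydroxybenzoate); the lower branch (steps 1 to 3) joins at step 8.

Steps most likely to fail

1. Step 7 (proposed new method). The seven-membered rhodacycle may undergo β-hydride elimination to a Heck-type vinylation product, or the alkyl group may fail to migrate onto the carbene, so that no ring closes. The fallback uses known chemistry only, sets out from 7 and returns at 10, which tautomerises to 11. Saponification (LiOH, THF–H2O) should give 2-(allyloxy)-5-bromo-3-chlorobenzoic acid F1. Carboxylate-directed ortho C–H allylation ([Ru(p-cymene)Cl2]2, K3PO4, allyl acetate) at the only free ortho position gives 6-allyl-2-(allyloxy)-5-bromo-3-chlorobenzoic acid F2. The acid chloride ((COCl)2, then MeNHOMe·HCl, Et3N) gives 6-allyl-2-(allyloxy)-5-bromo-3-chloro-N-methoxy-N-methylbenzamide F3, and vinylmagnesium bromide gives 1-[6-allyl-2-(allyloxy)-5-bromo-3-chlorophenyl]prop-2-en-1-one F4. Ring-closing metathesis with the second-generation Grubbs catalyst then forms the C2=C3 bond; the six-membered closure should outrun the seven-membered closure onto the O-allyl group because it is pulled forward by aromatisation.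

2. Step 8. The peri-hindered dianionic aryllithium may add too slowly to the hindered α-epoxy ketone, so that proton transfer or epoxide opening competes. The fallback reverses the order of events, sets out from 7 and 4 and returns at 14. Bromine–magnesium exchange of 7 with i-PrMgCl·LiCl (THF, −15 °C, ester tolerated) gives a less hindered aryl Grignard reagent, which adds to 12 in the presence of LaCl3·2LiCl to give methyl 2-(allyloxy)-3-chloro-5-[(1′R,2′R,3′R,4′S)-5′,8′-bis(allyloxy)-2′,3′-epoxy-1′,4′-dihydroxy-1′,2′,3′,4′-tetrahydronaphthalen-4′-yl]benzoate F5. Dimethylsulfoxonium methylide converts the ester into the corresponding aroyl sulfoxonium ylide F6. The annulation with 9 under the conditions of step 7 is then run on this advanced intermediate.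

3. Step 14. Deprotonation may compete with epoxidation: the peri phenoxide deactivates the enone, the trans epoxy alkoxide can undergo Payne-type epoxide migration, and face selectivity may erode. The fallback is a protecting-group detour that sets out from 20 and returns at 21. Silylation (TBSOTf, 2,6-lutidine) gives the 8,8′,1′-tris(tert-butyldimethylsilyl) ether of 20 F7; epoxidation (t-BuOOH, DBU) of this neutral enone from the same open face gives the tris-silylated 2,3-epoxide F8; HF·pyridine then removes the three silyl groups.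

Further compounds
F1 | step 7 | 2-(allyloxy)-5-bromo-3-chlorobenzoic acid | OC(=O)c1cc(Br)cc(Cl)c1OCC=C
F2 | step 7 | 6-allyl-2-(allyloxy)-5-bromo-3-chlorobenzoic acid | OC(=O)c1c(CC=C)c(Br)cc(Cl)c1OCC=C
F3 | step 7 | 6-allyl-2-(allyloxy)-5-bromo-3-chloro-N-methoxy-N-methylbenzamide | CON(C)C(=O)c1c(CC=C)c(Br)cc(Cl)c1OCC=C
F4 | step 7 | 1-[6-allyl-2-(allyloxy)-5-bromo-3-chlorophenyl]prop-2-en-1-one | C=CC(=O)c1c(CC=C)c(Br)cc(Cl)c1OCC=C
F5 | step 8 | methyl 2-(allyloxy)-3-chloro-5-[(1′R,2′R,3′R,4′S)-5′,8′-bis(allyloxy)-2′,3′-epoxy-1′,4′-dihydroxy-1′,2′,3′,4′-tetrahydronaphthalen-4′-yl]benzoate | C=CCOc1ccc(OCC=C)c2c1[C@](c1cc(Cl)c(OCC=C)c(C(=O)OC)c1)(O)[C@@H]1O[C@@H]1[C@@H]2O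
F6 | step 8 | aroyl sulfoxonium ylide derived from F5 | C=CCOc1ccc(OCC=C)c2c1[C@](c1cc(Cl)c(OCC=C)c(C(=O)C=S(C)(C)=O)c1)(O)[C@@H]1O[C@@H]1[C@@H]2O
F7 | step 14 | 8,8′,1′-tris(tert-butyldimethylsilyl) ether of 20 | O=C1c2c(O[Si](C)(C)C(C)(C)C)c(Cl)cc3c2[C@@]2(Oc4cc(Cl)c(O[Si](C)(C)C(C)(C)C)c5c4[C@]3(O2)[C@@H]2O[C@@H]2[C@H]5O[Si](C)(C)C(C)(C)C)C=C1
F8 | step 14 | 8,8′,1′-tris(tert-butyldimethylsilyl) ether of 21 | O=C1c2c(O[Si](C)(C)C(C)(C)C)c(Cl)cc3c2[C@@]2(Oc4cc(Cl)c(O[Si](C)(C)C(C)(C)C)c5c4[C@]3(O2)[C@@H]2O[C@@H]2[C@H]5O[Si](C)(C)C(C)(C)C)[C@@H]2O[C@H]12
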